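Amounts first: the flasks hold c(starting material) = 0.050 M with 5 mol% of free catalyst, and I must choose the bath for the next flask.

the same everywhere: starting material 0.050 M; free catalyst 5 mol%

| run | second substrate | capture agent | protic impurity | temperature | remark | time |
|---|---|---|---|---|---|---|
| Monday's | 1 equiv | 0.021 M | 5 mM | 35 °C | run made earlier |  |
| Thursday's | 1 equiv | 0.033 M | 5 mM | 55 °C | run made earlier |  |
| birch | 1.00 equiv | 0.0150 M | 5.00 mM | 55 °C |  | 8.0 d |
| elm | 1.00 equiv | 0.0150 M | 5.00 mM |  | at 40 °C until 6.0 d, from then on at 70 °C | 8.0 d |
| larch | 1.00 equiv | 0.0150 M | 5.00 mM | 40 °C |  | 8.0 d |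
| alder | 1.00 equiv | 0.0150 M | 5.00 mM | 70 °C |  | 8.0 d |

| run | time / d | target / % |
|---|---|---|
| Monday's | 3.00 | 4.5 |
| Monday's | 6.00 | 9.6 |
| Monday's | 10.0 | 14.2 |
| Monday's | 15.0 | 19.8 |
| Monday's | 20.0 | 23.8 |
| Thursday's | 1.25 | 16.5 |
| Thursday's | 2.50 | 29.5 |
| Thursday's | 4.00 | 39.4 |
| Thursday's | 5.00 | 44.6 |
| Thursday's | 6.00 | 50.2 |
| Thursday's | 8.00 | 57.9 |

(readings scatter by 0.5 percentage points)
- percent here means starting material units held: one side product counts as two
- what was read earlier has a scatter of 0.5 percentage points, one standard deviation
- on the list of suspects stand: starting material + free catalyst <-> catalyst intermediate A; catalyst intermediate A -> free catalyst + target; second substrate + free catalyst <-> catalyst intermediate B; catalyst intermediate B -> free catalyst + second product; catalyst intermediate B + capture agent -> trapped intermediate; second substrate + protic impurity -> quenched substrate; starting material + target -> side product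
- which flask leads in amount of target, in percent of the starting material charged ("all alike" within 1.5 percentage points) (birch / elm / larch / alder / all alike)
- how much target is there at the end, in percent of the starting material charged: birch
- how much target is there at the end, in percent of the starting material charged: elm
- how much target is there at the end, in percent of the starting material charged: larch
- how much target is there at the end, in percent of the starting material charged: alder

The suspects: starting material and second substrate each bind free catalyst, capture agent turns catalyst intermediate B into trapped intermediate, and starting material with target gives side product.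

1. For a fraction y of target I define the exposure E = −ln(1 − y). With steady catalyst, E grows as k·t, a pseudo-first-order loss of starting material, and exposures add from one bath to the next.

2. Early end. The first readings give 0.0153 d⁻¹ on Monday and 0.144 d⁻¹ on Thursday, so 94.2 kJ mol⁻¹. That puts k at 0.0276 d⁻¹ for 40 °C and 0.652 d⁻¹ for 70 °C.

3. Late end. Thursday's last reading gives E = 0.865, so that flask lost 25.0 % of its steady exposure.

4. Join. I assume this loss scales with c(capture agent). At 0.0150 M the kept share of exposure is then 88.6 %.

5. My reckoning gives birch 64.0 %, elm 72.8 % and alder 99.0 %. Larch reckons to 17.8 % with this kept share and to 19.8 % with no loss of exposure. The alder figure carries no term for side product.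

6. Decision: I set the bath of alder, which stands highest.

The forecast also names alder, with 63 %, 68 %, 19.5 % and 90 % for birch, elm, larch and alder, and it says “I trim alder for side product”, so its alder stands below mine.

The flasks give 66.1 % for birch, 70.9 % for elm, 20.2 % for larch and 93.6 % for alder, so alder leads.

    starting material + free catalyst ⇌ catalyst intermediate A (K = 28.0 M⁻¹, k = 0.310 M⁻¹ min⁻¹, Ea = 83.0 kJ mol⁻¹, ΔH = 5.00 kJ mol⁻¹)
    catalyst intermediate A → free catalyst + target (k = 0.0410 min⁻¹, Ea = 94.0 kJ mol⁻¹)
    second substrate + free catalyst ⇌ catalyst intermediate B (K = 95.0 M⁻¹, k = 0.240 M⁻¹ min⁻¹, Ea = 79.0 kJ mol⁻¹, ΔH = −59.0 kJ mol⁻¹)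
    catalyst intermediate B → free catalyst + second product (k = 0.170 min⁻¹, Ea = 101 kJ mol⁻¹)
    catalyst intermediate B + capture agent → trapped intermediate (k = 0.150 M⁻¹ min⁻¹, Ea = 67.0 kJ mol⁻¹)
    second substrate + protic impurity → quenched substrate (k = 0.110 M⁻¹ min⁻¹, Ea = 76.0 kJ mol⁻¹)
    starting material + target → side product (k = 6.20 × 10⁻⁴ M⁻¹ min⁻¹, Ea = 91.0 kJ mol⁻¹)
    (constants at 70 °C)

Alder has converted 99.6 % of its starting material and holds 93.6 % of target beside 6.07 % of side product, so my 99.0 % of target stands above the flask. At 8.00 d in alder, the forward step into catalyst intermediate A alone uses starting material 21 times as fast as the step into side product. For a flask like alder kept at 45 °C, the kept share 88.6 % gives 29.2 %, and that flask holds 32.2 % of target.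

Readings and results were generated by integration on assumed constants; scatter was added.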